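**Plan**
- Retrosynthetic cuts, in order: the C9–O ester bond, the C=C bond of the C5 propenal arm and the phenol O–allyl bond; then O1–C7a of the dihydrofuran; then C2–C3 (aldol); last the C3–C3a aryl–CH2 bond (Negishi coupling).
- Forward: ring A (from 4-fluoro-3-methoxybenzaldehyde) is iodinated next to fluorine and given a two-carbon arm. The arm is joined to ring B (O-allylvanillin) by a boron aldol, and the auxiliary is reduced off to the C9 alcohol. The dihydrofuran, the only ring formed, is then closed, and the enal, the ester and the free phenol come last.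
- Enabling feature: C7a of ring A is para to C5 and ortho to the C7 methoxyl, so with C5 as a formyl group a fluoride on C7a can be displaced by the alkoxide on C2.
- Stereochemistry: C2 (R) and C3 (S) are both set in the syn-aldol directed by (R)-4-benzyl-1,3-oxazolidin-2-one. The ring closure breaks no bond at either centre, so the syn diol monoether gives the trans ring.

Key step: step 11

Remark: benzofuran numbering is used throughout (O1, aryl-bearing C2, C3, C3a, C4–C7, C7a; C9 is the CH2O carbon on C3); read this way the target is the trans-(2R,3S) isomer.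

**Step 1**
Reactants: 1 4-fluoro-3-methoxybenzaldehyde
Product: 2 2-(4-fluoro-3-methoxyphenyl)-1,3-dioxolane
Conditions: HOCH2CH2OH, TsOH·H2O (cat.), toluene, reflux, Dean–Stark
Reagents that add atoms: ethane-1,2-diol, OCCO
Why: Acid-catalysed acetalisation with azeotropic removal of water masks the formyl group as a base-stable dioxolane that directs metalation only weakly.

**Step 2**
Reactants: 2 2-(4-fluoro-3-methoxyphenyl)-1,3-dioxolane
Product: 4 2-(4-fluoro-3-iodo-5-methoxyphenyl)-1,3-dioxolane, via aryllithium 3 (not isolated)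
Conditions: n-BuLi, PMDTA, THF, −78 °C; then I2, −78 °C → rt
Reagents that add atoms: iodine, II
Why: Directed ortho-metalation under acidity control: with lithium saturated by PMDTA the base should remove the proton next to fluorine (the C–H flanked by F and H) rather than the one between methoxyl and acetal, and iodinolysis at −78 °C traps aryllithium 3 before LiF can be lost.

**Step 3**
Reactants: 4 2-(4-fluoro-3-iodo-5-methoxyphenyl)-1,3-dioxolane
Product: 5 ethyl 2-[5-(1,3-dioxolan-2-yl)-2-fluoro-3-methoxyphenyl]acetate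
Conditions: BrZnCH2CO2Et (0.5 M stock solution), Pd2(dba)3 (cat.), XPhos, THF, 60 °C
Reagents that add atoms: (2-ethoxy-2-oxoethyl)zinc bromide, CCOC(=O)C[Zn]Br
Why: Negishi cross-coupling of a Reformatsky reagent (a zinc ester enolate) with the aryl iodide forms the C3–C3a bond under neutral conditions that spare the acetal and the C–F bond.

**Step 4**
Reactants: 5 ethyl 2-[5-(1,3-dioxolan-2-yl)-2-fluoro-3-methoxyphenyl]acetate
Product: 6 2-[5-(1,3-dioxolan-2-yl)-2-fluoro-3-methoxyphenyl]acetic acid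
Conditions: LiOH, THF/H2O, rt; then 1 M HCl to pH 4, 0 °C
Reagents that add atoms: lithium hydroxide, [Li+].[OH-]
Why: Ester saponification; the dioxolane is inert to hydroxide and should survive a brief, cold acidification to pH 4.

**Step 5**
Reactants: 6 2-[5-(1,3-dioxolan-2-yl)-2-fluoro-3-methoxyphenyl]acetic acid; 7 (R)-4-benzyl-1,3-oxazolidin-2-one
Product: 9 (4R)-4-benzyl-3-{2-[5-(1,3-dioxolan-2-yl)-2-fluoro-3-methoxyphenyl]acetyl}-1,3-oxazolidin-2-one, via mixed pivalic anhydride 8 (not isolated)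
Conditions: PivCl, Et3N, THF, −20 → 0 °C; then 7, LiCl, rt
Reagents that add atoms: none
Why: N-acylation of the oxazolidinone through the mixed pivalic anhydride (LiCl-promoted), which avoids the ketene-prone arylacetyl chloride.

**Step 6**
Reactants: 10 vanillin (4-hydroxy-3-methoxybenzaldehyde)
Product: 11 3-methoxy-4-(prop-2-enyloxy)benzaldehyde (O-allylvanillin)
Conditions: allyl bromide, K2CO3, DMF, rt
Reagents that add atoms: allyl bromide, C=CCBr
Why: Williamson etherification of the phenoxide; the allyl ether tolerates boron triflate, hydride, acid, base and ylide and can be removed at the end under neutral conditions.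

**Step 7**
Reactants: 9 (4R)-4-benzyl-3-{2-[5-(1,3-dioxolan-2-yl)-2-fluoro-3-methoxyphenyl]acetyl}-1,3-oxazolidin-2-one; 11 3-methoxy-4-(prop-2-enyloxy)benzaldehyde
Product: 14 (4R)-4-benzyl-3-{(2R,3R)-2-[5-(1,3-dioxolan-2-yl)-2-fluoro-3-methoxyphenyl]-3-hydroxy-3-[3-methoxy-4-(prop-2-enyloxy)phenyl]propanoyl}-1,3-oxazolidin-2-one, via boron Z-enolate 12 (not isolated), via boron aldolate 13 (not isolated)
Conditions: i-Pr2NEt, Bu2BOTf, CH2Cl2, −78 → 0 °C; then 11, −78 → 0 °C; then pH 7 buffer, MeOH, 30% H2O2, 0 °C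
Reagents that add atoms: none
Why: Evans boron syn-aldol: soft enolisation gives Z-enolate 12, which adds to 11 through a closed chair (Zimmerman–Traxler) transition state with the auxiliary carbonyl turned away from the enolate oxygen, so the (R)-benzyl group blocks one enolate face and both centres are set together as (2R,3R), which is C3-S and C2-R in benzofuran numbering; the amine is added before the triflate so that no free Lewis acid meets the dioxolane.

**Step 8**
Reactants: 14 the aldol adduct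
Product: 15 (1R,2S)-2-[5-(1,3-dioxolan-2-yl)-2-fluoro-3-methoxyphenyl]-1-[3-methoxy-4-(prop-2-enyloxy)phenyl]propane-1,3-diol
Conditions: LiBH4, MeOH (1 equiv), THF, 0 °C
Reagents that add atoms: none
Why: Reductive cleavage of the N-acyloxazolidinone (hydride attack on the exocyclic imide carbonyl) gives the primary C9 alcohol and should leave both stereocentres, the dioxolane, the allyl ether and the aryl fluoride untouched.

**Step 9**
Reactants: 15 (1R,2S)-2-[5-(1,3-dioxolan-2-yl)-2-fluoro-3-methoxyphenyl]-1-[3-methoxy-4-(prop-2-enyloxy)phenyl]propane-1,3-diol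
Product: 16 3-{(1R,2S)-1,3-dihydroxy-1-[3-methoxy-4-(prop-2-enyloxy)phenyl]propan-2-yl}-4-fluoro-5-methoxybenzaldehyde
Conditions: 1 M HCl, THF, rt
Reagents that add atoms: water, O
Why: Acid-catalysed acetal hydrolysis, placed before tritylation so that the acid never meets a trityl ether, and mild enough not to ionise the electron-rich benzylic alcohol.

**Step 10**
Reactants: 16 3-{(1R,2S)-1,3-dihydroxy-1-[3-methoxy-4-(prop-2-enyloxy)phenyl]propan-2-yl}-4-fluoro-5-methoxybenzaldehyde
Product: 17 4-fluoro-3-{(1R,2S)-1-hydroxy-1-[3-methoxy-4-(prop-2-enyloxy)phenyl]-3-(trityloxy)propan-2-yl}-5-methoxybenzaldehyde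
Conditions: TrCl, Et3N, DMAP (cat.), CH2Cl2, rt
Reagents that add atoms: trityl chloride, ClC(c1ccccc1)(c1ccccc1)c1ccccc1
Why: Selective tritylation of the primary alcohol (the bulky trityl electrophile does not engage the hindered secondary benzylic alcohol) masks the only other oxygen that could reach C7a.

**Step 11**
Reactants: 17 4-fluoro-3-{(1R,2S)-1-hydroxy-1-[3-methoxy-4-(prop-2-enyloxy)phenyl]-3-(trityloxy)propan-2-yl}-5-methoxybenzaldehyde
Product: 19 (2R,3S)-7-methoxy-2-[3-methoxy-4-(prop-2-enyloxy)phenyl]-3-(trityloxymethyl)-2,3-dihydro-1-benzofuran-5-carbaldehyde, via sodium alkoxide 18 (not isolated)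
Conditions: NaH, DMF, 0 °C → rt
Reagents that add atoms: none
Why: Sodium hydride converts the secondary benzylic alcohol into alkoxide 18, which adds to C7a of ring A; the negative charge taken up by the ring is delocalised onto the para C5 formyl oxygen and fluoride is then expelled (addition–elimination). The closest known reaction type is the intramolecular SNAr etherification of alkoxides on fluoroarenes carrying a para acyl group, a standard entry to 2,3-dihydrobenzofurans. The dihydrofuran ring (O1–C2–C3–C3a–C7a) closes in a 5-exo mode by formation of O1–C7a. No stereocentre is created and no bond at C2 or C3 is broken, so the syn (1R,2S) arrangement of 17 is carried into the trans (2R,3S) ring. Only chemoselectivity is needed: the C9 oxygen, which could close an isomeric five-membered ring on the same carbon, is held as a trityl ether that neither migrates nor is cleaved by fluoride, the formyl group has no α-hydrogen, and the C7 methoxyl, being meta to the formyl group, is not activated for displacement.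

**Step 12**
Reactants: 19 (2R,3S)-7-methoxy-2-[3-methoxy-4-(prop-2-enyloxy)phenyl]-3-(trityloxymethyl)-2,3-dihydro-1-benzofuran-5-carbaldehyde
Product: 20 (E)-3-{(2R,3S)-7-methoxy-2-[3-methoxy-4-(prop-2-enyloxy)phenyl]-3-(trityloxymethyl)-2,3-dihydro-1-benzofuran-5-yl}prop-2-enal
Conditions: Ph3P=CHCHO, toluene, 80 °C
Reagents that add atoms: (triphenylphosphoranylidene)acetaldehyde, O=CC=P(c1ccccc1)(c1ccccc1)c1ccccc1
Why: Wittig olefination with a formyl-stabilised ylide should give the (E)-enal directly; it is run while the substrate carries only ethers, before the ester is introduced.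

**Step 13**
Reactants: 20 (E)-3-{(2R,3S)-7-methoxy-2-[3-methoxy-4-(prop-2-enyloxy)phenyl]-3-(trityloxymethyl)-2,3-dihydro-1-benzofuran-5-yl}prop-2-enal
Product: 21 (E)-3-{(2R,3S)-3-(hydroxymethyl)-7-methoxy-2-[3-methoxy-4-(prop-2-enyloxy)phenyl]-2,3-dihydro-1-benzofuran-5-yl}prop-2-enal
Conditions: 80% aq. AcOH, 50 °C
Reagents that add atoms: none
Why: Acid-catalysed solvolysis of the trityl ether (the trityl cation is captured by water) under conditions too weak to ionise the benzylic C2–O1 bond or harm the enal.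

**Step 14**
Reactants: 21 (E)-3-{(2R,3S)-3-(hydroxymethyl)-7-methoxy-2-[3-methoxy-4-(prop-2-enyloxy)phenyl]-2,3-dihydro-1-benzofuran-5-yl}prop-2-enal; 22 3-methylbutanoyl chloride
Product: 23 {(2R,3S)-7-methoxy-2-[3-methoxy-4-(prop-2-enyloxy)phenyl]-5-[(E)-3-oxoprop-1-enyl]-2,3-dihydro-1-benzofuran-3-yl}methyl 3-methylbutanoate
Conditions: pyridine, DMAP (cat.), CH2Cl2, 0 °C → rt
Reagents that add atoms: none
Why: DMAP-catalysed acylation of the primary alcohol with the acid chloride; no other nucleophilic group is present.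

**Step 15**
Reactants: 23 {(2R,3S)-7-methoxy-2-[3-methoxy-4-(prop-2-enyloxy)phenyl]-5-[(E)-3-oxoprop-1-enyl]-2,3-dihydro-1-benzofuran-3-yl}methyl 3-methylbutanoate
Product: 24 {(2R,3S)-2-(4-hydroxy-3-methoxyphenyl)-7-methoxy-5-[(E)-3-oxoprop-1-enyl]-2,3-dihydro-1-benzofuran-3-yl}methyl 3-methylbutanoate
Conditions: Pd(PPh3)4 (cat.), N-methylaniline, THF, rt
Reagents that add atoms: none
Why: Tsuji–Trost-type deallylation: zerovalent palladium ionises the aryl allyl ether to a π-allylpalladium phenoxide and the weakly basic aniline captures the allyl group, neutral conditions that should leave the enal, the ester and the benzylic ether intact.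

**Compound list**
1 | 4-fluoro-3-methoxybenzaldehyde | COc1cc(C=O)ccc1F | starting material
2 | 2-(4-fluoro-3-methoxyphenyl)-1,3-dioxolane | COc1cc(C2OCCO2)ccc1F | intermediate
3 | [5-(1,3-dioxolan-2-yl)-2-fluoro-3-methoxyphenyl]lithium | COc1cc(C2OCCO2)cc([Li])c1F | intermediate (not isolated)
4 | 2-(4-fluoro-3-iodo-5-methoxyphenyl)-1,3-dioxolane | COc1cc(C2OCCO2)cc(I)c1F | intermediate
5 | ethyl 2-[5-(1,3-dioxolan-2-yl)-2-fluoro-3-methoxyphenyl]acetate | CCOC(=O)Cc1cc(C2OCCO2)cc(OC)c1F | intermediate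
6 | 2-[5-(1,3-dioxolan-2-yl)-2-fluoro-3-methoxyphenyl]acetic acid | OC(=O)Cc1cc(C2OCCO2)cc(OC)c1F | intermediate
7 | (R)-4-benzyl-1,3-oxazolidin-2-one | O=C1N[C@H](Cc2ccccc2)CO1 | starting material
8 | 2-[5-(1,3-dioxolan-2-yl)-2-fluoro-3-methoxyphenyl]acetic 2,2-dimethylpropanoic anhydride | CC(C)(C)C(=O)OC(=O)Cc1cc(C2OCCO2)cc(OC)c1F | intermediate (not isolated)
9 | (4R)-4-benzyl-3-{2-[5-(1,3-dioxolan-2-yl)-2-fluoro-3-methoxyphenyl]acetyl}-1,3-oxazolidin-2-one | COc1cc(C2OCCO2)cc(CC(=O)N2C(=O)OC[C@H]2Cc2ccccc2)c1F | intermediate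
10 | vanillin (4-hydroxy-3-methoxybenzaldehyde) | COc1cc(C=O)ccc1O | starting material
11 | 3-methoxy-4-(prop-2-enyloxy)benzaldehyde | COc1cc(C=O)ccc1OCC=C | intermediate
12 | (4R)-4-benzyl-3-{(Z)-1-(dibutylboranyloxy)-2-[5-(1,3-dioxolan-2-yl)-2-fluoro-3-methoxyphenyl]ethenyl}-1,3-oxazolidin-2-one | CCCCB(CCCC)O/C(=C\c1cc(C2OCCO2)cc(OC)c1F)N1C(=O)OC[C@H]1Cc1ccccc1 | intermediate (not isolated)
13 | (4R)-4-benzyl-3-{(2R,3R)-3-(dibutylboranyloxy)-2-[5-(1,3-dioxolan-2-yl)-2-fluoro-3-methoxyphenyl]-3-[3-methoxy-4-(prop-2-enyloxy)phenyl]propanoyl}-1,3-oxazolidin-2-one | COc1cc([C@H](OB(CCCC)CCCC)[C@H](C(=O)N2C(=O)OC[C@H]2Cc2ccccc2)c2cc(C3OCCO3)cc(OC)c2F)ccc1OCC=C | intermediate (not isolated)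
14 | (4R)-4-benzyl-3-{(2R,3R)-2-[5-(1,3-dioxolan-2-yl)-2-fluoro-3-methoxyphenyl]-3-hydroxy-3-[3-methoxy-4-(prop-2-enyloxy)phenyl]propanoyl}-1,3-oxazolidin-2-one | COc1cc([C@H](O)[C@H](C(=O)N2C(=O)OC[C@H]2Cc2ccccc2)c2cc(C3OCCO3)cc(OC)c2F)ccc1OCC=C | intermediate
15 | (1R,2S)-2-[5-(1,3-dioxolan-2-yl)-2-fluoro-3-methoxyphenyl]-1-[3-methoxy-4-(prop-2-enyloxy)phenyl]propane-1,3-diol | COc1cc([C@H](O)[C@H](CO)c2cc(C3OCCO3)cc(OC)c2F)ccc1OCC=C | intermediate
16 | 3-{(1R,2S)-1,3-dihydroxy-1-[3-methoxy-4-(prop-2-enyloxy)phenyl]propan-2-yl}-4-fluoro-5-methoxybenzaldehyde | COc1cc([C@H](O)[C@H](CO)c2cc(C=O)cc(OC)c2F)ccc1OCC=C | intermediate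
17 | 4-fluoro-3-{(1R,2S)-1-hydroxy-1-[3-methoxy-4-(prop-2-enyloxy)phenyl]-3-(trityloxy)propan-2-yl}-5-methoxybenzaldehyde | COc1cc([C@H](O)[C@H](COC(c2ccccc2)(c2ccccc2)c2ccccc2)c2cc(C=O)cc(OC)c2F)ccc1OCC=C | intermediate
18 | sodium (1R,2S)-2-(2-fluoro-5-formyl-3-methoxyphenyl)-1-[3-methoxy-4-(prop-2-enyloxy)phenyl]-3-(trityloxy)propan-1-olate | [Na+].COc1cc([C@H]([O-])[C@H](COC(c2ccccc2)(c2ccccc2)c2ccccc2)c2cc(C=O)cc(OC)c2F)ccc1OCC=C | intermediate (not isolated)
19 | (2R,3S)-7-methoxy-2-[3-methoxy-4-(prop-2-enyloxy)phenyl]-3-(trityloxymethyl)-2,3-dihydro-1-benzofuran-5-carbaldehyde | COc1cc([C@@H]2Oc3c(OC)cc(C=O)cc3[C@H]2COC(c2ccccc2)(c2ccccc2)c2ccccc2)ccc1OCC=C | intermediate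
20 | (E)-3-{(2R,3S)-7-methoxy-2-[3-methoxy-4-(prop-2-enyloxy)phenyl]-3-(trityloxymethyl)-2,3-dihydro-1-benzofuran-5-yl}prop-2-enal | COc1cc([C@@H]2Oc3c(OC)cc(/C=C/C=O)cc3[C@H]2COC(c2ccccc2)(c2ccccc2)c2ccccc2)ccc1OCC=C | intermediate
21 | (E)-3-{(2R,3S)-3-(hydroxymethyl)-7-methoxy-2-[3-methoxy-4-(prop-2-enyloxy)phenyl]-2,3-dihydro-1-benzofuran-5-yl}prop-2-enal | COc1cc([C@@H]2Oc3c(OC)cc(/C=C/C=O)cc3[C@H]2CO)ccc1OCC=C | intermediate
22 | 3-methylbutanoyl chloride | CC(C)CC(Cl)=O | starting material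
23 | {(2R,3S)-7-methoxy-2-[3-methoxy-4-(prop-2-enyloxy)phenyl]-5-[(E)-3-oxoprop-1-enyl]-2,3-dihydro-1-benzofuran-3-yl}methyl 3-methylbutanoate | COc1cc([C@@H]2Oc3c(OC)cc(/C=C/C=O)cc3[C@H]2COC(=O)CC(C)C)ccc1OCC=C | intermediate
24 | {(2R,3S)-2-(4-hydroxy-3-methoxyphenyl)-7-methoxy-5-[(E)-3-oxoprop-1-enyl]-2,3-dihydro-1-benzofuran-3-yl}methyl 3-methylbutanoate | COc1cc([C@@H]2Oc3c(OC)cc(/C=C/C=O)cc3[C@H]2COC(=O)CC(C)C)ccc1O | target

**Step count**
Total: 15 steps. Longest linear sequence: 14 steps (steps 1–5 and 7–15 from 1; step 6 is a one-step branch).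

**Steps most likely to fail**

1. Step 2. The base may metalate the ring position between methoxyl and acetal instead of the one next to fluorine, or the ortho-fluoroaryllithium may lose LiF to an aryne before it is iodinated. The fallback sets out from 2 and replaces deprotonation by a sterically governed C–H borylation. With [Ir(OMe)(cod)]2, 4,4'-di-tert-butyl-2,2'-bipyridine and B2pin2 in THF at 80 °C, only the C–H flanked by fluorine and hydrogen is unhindered, which should give 2-[5-(1,3-dioxolan-2-yl)-2-fluoro-3-methoxyphenyl]-4,4,5,5-tetramethyl-1,3,2-dioxaborolane F1. Iododeboronation of the boronate (NaI, TsNClNa, aqueous THF, rt) comes back to the route at 4.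

2. Step 11. The alkoxide may be consumed at the formyl group of a second molecule (hemiacetal formation, hydride transfer from the benzylic alkoxide to the aldehyde) faster than it closes the ring. The fallback sets out from 17 and exchanges the activating group for one that cannot accept hydride. Oxidative amination of the aldehyde (I2, aqueous NH3, THF, rt) should give 4-fluoro-3-{(1R,2S)-1-hydroxy-1-[3-methoxy-4-(prop-2-enyloxy)phenyl]-3-(trityloxy)propan-2-yl}-5-methoxybenzonitrile F2. The same ring closure para to the cyano group (NaH, DMF, 0 °C → rt) gives (2R,3S)-7-methoxy-2-[3-methoxy-4-(prop-2-enyloxy)phenyl]-3-(trityloxymethyl)-2,3-dihydro-1-benzofuran-5-carbonitrile F3. Partial reduction of the nitrile (i-Bu2AlH, toluene, −78 °C, then hydrolysis of the imine on wet silica gel) comes back to the route at 19.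

3. Step 12. The product enal may react again with the ylide (chain growth to the dienal), or the electron-rich aldehyde may convert only slowly. The fallback sets out from 19 and builds the enal in three standard operations before any ester is present. Horner–Wadsworth–Emmons olefination (triethyl phosphonoacetate, NaH, THF, 0 °C → rt) should give ethyl (E)-3-{(2R,3S)-7-methoxy-2-[3-methoxy-4-(prop-2-enyloxy)phenyl]-3-(trityloxymethyl)-2,3-dihydro-1-benzofuran-5-yl}prop-2-enoate F4. Reduction (i-Bu2AlH, CH2Cl2, −78 °C) gives (E)-3-{(2R,3S)-7-methoxy-2-[3-methoxy-4-(prop-2-enyloxy)phenyl]-3-(trityloxymethyl)-2,3-dihydro-1-benzofuran-5-yl}prop-2-en-1-ol F5. Allylic oxidation (MnO2, CH2Cl2, rt) comes back to the route at 20.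

**Further compounds**
F1 | step 2 | 2-[5-(1,3-dioxolan-2-yl)-2-fluoro-3-methoxyphenyl]-4,4,5,5-tetramethyl-1,3,2-dioxaborolane | COc1cc(C2OCCO2)cc(B2OC(C)(C)C(C)(C)O2)c1F
F2 | step 11 | 4-fluoro-3-{(1R,2S)-1-hydroxy-1-[3-methoxy-4-(prop-2-enyloxy)phenyl]-3-(trityloxy)propan-2-yl}-5-methoxybenzonitrile | COc1cc([C@H](O)[C@H](COC(c2ccccc2)(c2ccccc2)c2ccccc2)c2cc(C#N)cc(OC)c2F)ccc1OCC=C
F3 | step 11 | (2R,3S)-7-methoxy-2-[3-methoxy-4-(prop-2-enyloxy)phenyl]-3-(trityloxymethyl)-2,3-dihydro-1-benzofuran-5-carbonitrile | COc1cc([C@@H]2Oc3c(OC)cc(C#N)cc3[C@H]2COC(c2ccccc2)(c2ccccc2)c2ccccc2)ccc1OCC=C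
F4 | step 12 | ethyl (E)-3-{(2R,3S)-7-methoxy-2-[3-methoxy-4-(prop-2-enyloxy)phenyl]-3-(trityloxymethyl)-2,3-dihydro-1-benzofuran-5-yl}prop-2-enoate | COc1cc([C@@H]2Oc3c(OC)cc(/C=C/C(=O)OCC)cc3[C@H]2COC(c2ccccc2)(c2ccccc2)c2ccccc2)ccc1OCC=C
F5 | step 12 | (E)-3-{(2R,3S)-7-methoxy-2-[3-methoxy-4-(prop-2-enyloxy)phenyl]-3-(trityloxymethyl)-2,3-dihydro-1-benzofuran-5-yl}prop-2-en-1-ol | COc1cc([C@@H]2Oc3c(OC)cc(/C=C/CO)cc3[C@H]2COC(c2ccccc2)(c2ccccc2)c2ccccc2)ccc1OCC=C
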